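(The earlier runs and the new flask were computed for an exercise; noise was put on by code.)

Nucleophile could be balanced without any rate. By the candidate steps, each electrophile that reacted took one nucleophile, and each target that went on to over-reaction product took a second. So with nucleophile, free and protonated, used up, the reacted part of the electrophile had to equal half of the charged ratio c(nucleophile)/c(electrophile), plus half of the target standing. I called the first term the nucleophile budget, 75.0 %.

in all of them: electrophile 0.050 M

| charge | nucleophile | free base | remark | time |
|---|---|---|---|---|
| alder | 0.075 M | 0.047 M | run made earlier |  |
| birch | 0.075 M | 0.23 M | run made earlier |  |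
| dawn | 0.0750 M | 0.300 M |  | 20 min |
| noon | 0.0750 M | 0.150 M |  | 20 min |
| midnight | 0.0750 M | 0.0750 M |  | 20 min |

| run | time / min | electrophile / % | target / % |
|---|---|---|---|
| alder | 2.00 | 61 | 11 |
| alder | 4.00 | 52 | 12 |
| alder | 6.00 | 45 | 8 |
| alder | 8.00 | 37 | 15 |
| alder | 10.0 | 35 | 8 |
| alder | 12.0 | 37 | 7 |
| alder | 15.0 | 30 | 4 |
| birch | 2.00 | 63 | 13 |
| birch | 4.00 | 48 | 10 |
| birch | 6.00 | 40 | 8 |
| birch | 8.00 | 33 | 7 |
| birch | 10.0 | 33 | 7 |
| birch | 12.0 | 33 | 5 |
| birch | 15.0 | 31 | 7 |

(standard deviation of a reading: 2 percentage points)

- part of the electrophile that has reacted at the end, dawn
- part of the electrophile that has reacted at the end, noon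
- part of the electrophile that has reacted at the end, midnight
- what raising the concentration of free base from its lowest to its highest value here does to the part of the electrophile that has reacted (changes below 5 percentage points count as none) (it falls / no change / it rises)

- the analysis behind the earlier runs scatters by 2 percentage points, standard deviation
- candidate steps: electrophile + nucleophile -> acid set free + target; nucleophile + acid set free <-> protonated nucleophile; acid set free + free base <-> salt of the base; nucleophile + target -> over-reaction product; acid set free -> by-product carried off

This is what I left you on the bench. Dawn, noon and midnight hold the same electrophile and nucleophile, and the nucleophile falls short of two per electrophile, which makes it the limiting reagent. Alder and birch differed in base by a factor of 4.89, yet their electrophile stood at 30 % and 31 % at the last reading, against a scatter of 2 percentage points. The acid set free could reach about 0.0375 M, less than the 0.0750 M of free base in midnight, the lowest charge of the new flasks. So I expected no effect from the base.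

Expect over-reaction product, target near the 7 % read in birch, and unreacted electrophile. Birch had reached 69.0 % at 15.0 min, 6 points under the budget, so I committed to the budget itself, 75.0 %, for dawn, noon and midnight. Leave the ratio of the charges alone, since the budget reads that ratio.

The forecast gave 71 %, 71 % and 71 % for dawn, noon and midnight, lower than my figure, and no change: “All three new runs have base in excess of the acid, so they should match, with no trend.”

The flasks gave 74.8 %, 74.4 % and 73.8 %, so no change, with 0.95 points from lowest to highest base.

    electrophile + nucleophile → acid set free + target (k = 0.0740 /M/s)
    nucleophile + acid set free ⇌ protonated nucleophile, settled at all times (K = 170 /M)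
    acid set free + free base ⇌ salt of the base (K = 1500 /M, k = 0.240 /M/s)
    nucleophile + target → over-reaction product (k = 0.440 /M/s)
    acid set free → by-product carried off (k = 0.00640 /s)

In noon at 2.13 min, nucleophile had a half-life of 5.0 min by the first step and 4.6 min by over-reaction, and target was made at 0.924 of the rate at which it was used up. At 20.0 min noon held 5.16 % target beside 69.3 % over-reaction product. Left for 200 min, noon had 0 % nucleophile and 4.59 % target, and the budget plus half of that target gives 77.3 %, against 77.3 % computed. With 0.12 M electrophile in noon's recipe the budget is 31.2 %, and half of its 11.4 % target raises that to 36.9 %; the computed result is 37.0 %, with nucleophile at 0 %.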